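**Plan**

1. Numbering: ring C1 (=CH2), C2, C3, C4 (OAc), C5 (CMe2), C6; chain C7–C22 outward from C6. The ring together with C7 is a 7,7-dimethyl-2-methylenebicyclo[3.1.1]heptane (β-pinene-type) frame in which a C4–C7 bond has been exchanged for C4–O: the oxygen on C4 and C7 on C6 sit cis on the two carbons flanking C5, and C1 bears the methylene. This feature lets a vinylketene [2+2] build the ring.
2. Retrosynthesis: cut C8–C9 (alkyl–alkenyl coupling), take off C8 (one-carbon homologation at C7), re-form C4–C7 from C4–O (retro Baeyer–Villiger), then cut C5–C6 and C4–C7 together (retro [2+2]) back to geranoyl chloride.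
3. Forward: geranic acid → acid chloride → vinylketene, whose intramolecular crossed [2+2] closes the six-membered ring and the cyclobutanone in one event. Ozonolysis, oxygen insertion and re-methylenation give the bridged lactone, which is taken through lactol, Wittig homologation/acetylation, resolution, hydrolysis, reduction and iodination to the C8 iodide.
4. The C9–C22 alkenyl iodide is made from (E,E)-farnesol (bromide, propargylation–methylation, hydrozirconation–iodination) and joined last by Negishi coupling.
5. Stereochemistry: the cis C4–O/C6–C7 relation comes from the one-carbon bridge of the bicycle and retentive migration of C4; the absolute configuration from a lipase resolution of the racemic acetate; the C9=C10 geometry from syn hydrozirconation and retentive coupling; the other E alkenes from farnesol.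

Key step: step 2

Remark: geranic acid is taken as its 2E isomer (main component of the commercial acid); compounds 4–10 are racemic and their SMILES show the enantiomer that is carried on.
Remark: the lipase is assumed to follow the usual preference for esters of secondary carbinols (the R carbinol carbon is hydrolysed first), so that the (1S)-acetate is the one left.

**Route**

Step 1
Reactants: 1 (2E)-geranic acid
Product: 2 (2E)-geranoyl chloride
Conditions: (COCl)2, DMF (cat.), CH2Cl2, 0 °C → rt; volatiles removed, crude chloride used directly
Reagents that add atoms: oxalyl chloride, ClC(=O)C(=O)Cl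
Why: Acid chloride formation with oxalyl chloride under chloroiminium (Vilsmeier-type) catalysis is mild and gives only gaseous by-products, so both alkenes and the 2E geometry should survive.

Step 2
Reactants: 2 (2E)-geranoyl chloride
Product: 4 rac-7,7-dimethyl-2-methylidenebicyclo[3.1.1]heptan-6-one, via vinylketene 3 (not isolated)
Conditions: Et3N (3 equiv), toluene, reflux; 2 added slowly (final concentration about 0.02 M)
Reagents that add atoms: none
Why: Et3N removes a proton from the C3 methyl of 2 (the future exocyclic CH2 on C1, held cis to the acyl group in the 2E chloride) with loss of chloride, a 1,4-dehydrochlorination that gives vinylketene 3, O=C7=C6H–C1(=CH2)–C2H2–C3H2–C4H=C5Me2. The ketene C7=C6 then adds thermally across C4=C5 in an asynchronous [2+2] in which electrophilic C7 bonds to the less substituted C4 and the tertiary cationic character developing at C5 collapses onto C6; the closest known reaction type is the intramolecular ketene–alkene cycloaddition of vinylketenes generated from dienoyl chlorides. The six-membered carbocycle closes through C5–C6 in an endo sense (both alkene carbons end up in the ring) and the cyclobutanone closes through C4–C7, the two rings sharing C4, C5 and C6 as a bicyclo[3.1.1]heptan-6-one. The two new stereocentres, the bridgeheads C4 and C6, are locked cis by the one-carbon bridges C5 and C7, so only one relative configuration can form; nothing controls the absolute sense and 4 is racemic. The step needs crossed rather than fused regiochemistry, which the three-atom tether and the cation-stabilising CMe2 terminus secure, and it needs cyclisation to outrun ketene dimerisation, which slow addition at high dilution secures.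

Step 3
Reactants: 4 rac-7,7-dimethyl-2-methylidenebicyclo[3.1.1]heptan-6-one
Product: 5 rac-7,7-dimethylbicyclo[3.1.1]heptane-2,6-dione
Conditions: O3, CH2Cl2, −78 °C; then Me2S, −78 °C → rt; crude dione used at once
Reagents that add atoms: ozone, [O-][O+]=O
Why: Ozonolysis cleaves only the electron-rich exocyclic alkene (the cyclobutanone is inert to ozone), and the anhydrous reductive work-up avoids nucleophiles that could open the strained 1,3-dione, whose bridgehead C6–H cannot enolise.

Step 4
Reactants: 5 rac-7,7-dimethylbicyclo[3.1.1]heptane-2,6-dione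
Product: 6 rac-8,8-dimethyl-6-oxabicyclo[3.2.1]octane-2,7-dione
Conditions: mCPBA (dried, 1.1 equiv), CH2Cl2, 0 °C
Reagents that add atoms: mCPBA, OOC(=O)c1cccc(Cl)c1
Why: Baeyer–Villiger oxidation takes place at the strained cyclobutanone much faster than at the cyclohexanone, and because C6 is now attached to an electron-withdrawing carbonyl its migratory aptitude should fall below that of the unactivated secondary C4, so oxygen is inserted into C4–C7 with retention at C4 and the cis C4–O/C6–C7 relation of the target is fixed.

Step 5
Reactants: 6 rac-8,8-dimethyl-6-oxabicyclo[3.2.1]octane-2,7-dione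
Product: 7 rac-8,8-dimethyl-2-methylidene-6-oxabicyclo[3.2.1]octan-7-one
Conditions: Ph3PCH3Br (1.5 equiv), KN(SiMe3)2 (1.4 equiv), THF, 0 °C; then 6, 0 °C → rt
Reagents that add atoms: methyltriphenylphosphonium bromide, C[P+](c1ccccc1)(c1ccccc1)c1ccccc1.[Br-]
Why: Wittig methylenation is selective for the ketone over the lactone, and as the bridgehead hydrogen between the two carbonyls cannot be removed the ylide is not consumed as a base by the 1,3-dicarbonyl unit.

Step 6
Reactants: 7 rac-8,8-dimethyl-2-methylidene-6-oxabicyclo[3.2.1]octan-7-one
Product: 8 rac-8,8-dimethyl-2-methylidene-6-oxabicyclo[3.2.1]octan-7-ol (lactol)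
Conditions: i-Bu2AlH (1.1 equiv), CH2Cl2, −78 °C; aq. potassium sodium tartrate
Reagents that add atoms: none
Why: Partial reduction of the γ-lactone with i-Bu2AlH stops at the stable aluminium hemiacetal at −78 °C and should give the bridged lactol as an anomer mixture without touching the alkene.

Step 7
Reactants: 8 rac-8,8-dimethyl-2-methylidene-6-oxabicyclo[3.2.1]octan-7-ol
Product: 10 rac-cis-3-(2-methoxyethenyl)-2,2-dimethyl-4-methylidenecyclohexyl acetate (E/Z mixture), via hydroxy enol ether 9 (not isolated)
Conditions: MeOCH2PPh3Cl (3.5 equiv), KN(SiMe3)2 (3.3 equiv), THF, 0 °C; 8, 0 °C → rt; then Ac2O, DMAP (cat.), 0 °C → rt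
Reagents that add atoms: (methoxymethyl)triphenylphosphonium chloride, COC[P+](c1ccccc1)(c1ccccc1)c1ccccc1.[Cl-]; acetic anhydride, CC(=O)OC(C)=O
Why: Wittig olefination of the lactol through its open hydroxy aldehyde form adds C8 as a methyl enol ether (the aldehyde is present only in low concentration and its cis, diequatorial arrangement is the stable one, which should keep C6 from epimerising), and the C4 alkoxide set free is acetylated in the same flask.

Step 8
Reactants: 10 rac-cis-3-(2-methoxyethenyl)-2,2-dimethyl-4-methylidenecyclohexyl acetate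
Product: 11 (1S,3R)-3-(2-methoxyethenyl)-2,2-dimethyl-4-methylidenecyclohexyl acetate (E/Z mixture)
Conditions: Burkholderia cepacia lipase (immobilised), NaH2PO4/Na2HPO4 buffer pH 7, t-BuOMe co-solvent, 30 °C, run slightly past half conversion; alcohol removed by chromatography
Reagents that add atoms: none
Why: Lipase-catalysed hydrolytic kinetic resolution: the enzyme should hydrolyse the enantiomer whose carbinol carbon is R (large CMe2 side, medium CH2 side), leaving the (1S,3R)-acetate needed for the target unchanged, and running past half conversion should raise its enantiomeric purity even if the selectivity is only moderate.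

Step 9
Reactants: 11 (1S,3R)-3-(2-methoxyethenyl)-2,2-dimethyl-4-methylidenecyclohexyl acetate
Product: 12 (1S,3R)-2,2-dimethyl-4-methylidene-3-(2-oxoethyl)cyclohexyl acetate
Conditions: 1 M HCl (aq), THF, 0 °C → rt
Reagents that add atoms: water, O
Why: Acid hydrolysis of the enol ether (C-protonation, hemiacetal, loss of methanol) converges both geometric isomers on one aldehyde, and the short, cold treatment should spare the acetate and the exocyclic alkene.

Step 10
Reactants: 12 (1S,3R)-2,2-dimethyl-4-methylidene-3-(2-oxoethyl)cyclohexyl acetate
Product: 13 (1S,3R)-3-(2-hydroxyethyl)-2,2-dimethyl-4-methylidenecyclohexyl acetate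
Conditions: NaBH4, MeOH, 0 °C
Reagents that add atoms: none
Why: Borohydride reduction of the unhindered aldehyde is fast at 0 °C and should leave the hindered secondary acetate untouched.

Step 11
Reactants: 13 (1S,3R)-3-(2-hydroxyethyl)-2,2-dimethyl-4-methylidenecyclohexyl acetate
Product: 14 (1S,3R)-3-(2-iodoethyl)-2,2-dimethyl-4-methylidenecyclohexyl acetate
Conditions: I2, PPh3, imidazole, CH2Cl2, 0 °C → rt
Reagents that add atoms: iodine, [I][I]
Why: Appel-type iodination (alkoxyphosphonium formation, then SN2 displacement by iodide) converts the primary alcohol under nearly neutral conditions that the acetate and the alkene tolerate.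

Step 12
Reactants: 15 (2E,6E)-farnesol
Product: 16 (2E,6E)-farnesyl bromide
Conditions: PBr3, Et2O, 0 °C
Reagents that add atoms: phosphorus tribromide, BrP(Br)Br
Why: Bromination of the primary allylic alcohol with PBr3 at 0 °C proceeds by SN2 displacement of the phosphite ester without allylic transposition, so the 2E geometry is kept.

Step 13
Reactants: 16 (2E,6E)-farnesyl bromide
Product: 18 (6E,10E)-7,11,15-trimethylhexadeca-6,10,14-trien-2-yne, via lithium acetylide 17 (not isolated)
Conditions: propyne, n-BuLi (2 equiv), TMEDA, Et2O/hexane, −78 → 0 °C; 16, −78 °C → rt; then MeI, THF, 0 °C → rt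
Reagents that add atoms: propyne, CC#C; iodomethane, CI
Why: SN2 alkylation of 1,3-dilithiopropyne at its sp3 carbon by the primary allylic bromide adds C9–C11, and the lithium acetylide that remains is methylated in the same flask to give the 2-alkyne, the trisubstituted alkenes being inert to both operations.

Step 14
Reactants: 18 (6E,10E)-7,11,15-trimethylhexadeca-6,10,14-trien-2-yne
Product: 20 (2E,6E,10E)-2-iodo-7,11,15-trimethylhexadeca-2,6,10,14-tetraene, via alkenylzirconocene chloride 19 (not isolated)
Conditions: Cp2Zr(H)Cl (2.5 equiv), THF, 50 °C; then I2, THF, 0 °C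
Reagents that add atoms: iodine, [I][I]
Why: Hydrozirconation adds Zr–H syn across the alkyne far faster than across the trisubstituted alkenes and, under equilibrating conditions with excess reagent, should place zirconium on the less hindered methyl-bearing carbon, so that iodinolysis with retention gives the (E)-2-iodo-2-alkene.

Step 15
Reactants: 14 (1S,3R)-3-(2-iodoethyl)-2,2-dimethyl-4-methylidenecyclohexyl acetate; 20 (2E,6E,10E)-2-iodo-7,11,15-trimethylhexadeca-2,6,10,14-tetraene
Product: 22 (1S,3R)-2,2-dimethyl-4-methylidene-3-[(3E,7E,11E)-3,8,12,16-tetramethylheptadeca-3,7,11,15-tetraen-1-yl]cyclohexyl acetate, via alkylzinc iodide 21 (not isolated)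
Conditions: 14, Zn dust (activated with BrCH2CH2Br and Me3SiCl), LiCl, THF, 40 °C; then 20, PdCl2(dppf) (5 mol %), THF, rt → 40 °C
Reagents that add atoms: none
Why: Negishi coupling: zinc inserts into the primary C–I bond in the presence of the acetate, and palladium-catalysed cross-coupling of the alkylzinc with the alkenyl iodide proceeds with retention of alkene geometry, forming C8–C9 as the E trisubstituted alkene and completing the target.

**Compound list**

1 | (2E)-3,7-dimethylocta-2,6-dienoic acid (geranic acid) | CC(C)=CCC/C(C)=C/C(=O)O | starting material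
2 | (2E)-3,7-dimethylocta-2,6-dienoyl chloride (geranoyl chloride) | CC(C)=CCC/C(C)=C/C(=O)Cl | intermediate
3 | 7-methyl-3-methylideneocta-1,6-dien-1-one (vinylketene, not isolated) | CC(C)=CCCC(=C)C=C=O | intermediate
4 | rac-7,7-dimethyl-2-methylidenebicyclo[3.1.1]heptan-6-one (1R,5S enantiomer drawn) | C=C1CC[C@@H]2C(=O)[C@H]1C2(C)C | intermediate
5 | rac-7,7-dimethylbicyclo[3.1.1]heptane-2,6-dione | O=C1CC[C@@H]2C(=O)[C@H]1C2(C)C | intermediate
6 | rac-8,8-dimethyl-6-oxabicyclo[3.2.1]octane-2,7-dione | O=C1CC[C@@H]2OC(=O)[C@H]1C2(C)C | intermediate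
7 | rac-8,8-dimethyl-2-methylidene-6-oxabicyclo[3.2.1]octan-7-one (1R,5S enantiomer drawn) | C=C1CC[C@@H]2OC(=O)[C@H]1C2(C)C | intermediate
8 | rac-8,8-dimethyl-2-methylidene-6-oxabicyclo[3.2.1]octan-7-ol (lactol, both anomers) | C=C1CC[C@@H]2OC(O)[C@H]1C2(C)C | intermediate
9 | rac-cis-3-(2-methoxyethenyl)-2,2-dimethyl-4-methylidenecyclohexan-1-ol (E/Z; formed as its potassium alkoxide, not isolated) | C=C1CC[C@H](O)C(C)(C)[C@@H]1C=COC | intermediate
10 | rac-cis-3-(2-methoxyethenyl)-2,2-dimethyl-4-methylidenecyclohexyl acetate (E/Z) | C=C1CC[C@H](OC(C)=O)C(C)(C)[C@@H]1C=COC | intermediate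
11 | (1S,3R)-3-(2-methoxyethenyl)-2,2-dimethyl-4-methylidenecyclohexyl acetate (E/Z, single enantiomer) | C=C1CC[C@H](OC(C)=O)C(C)(C)[C@@H]1C=COC | intermediate
12 | (1S,3R)-2,2-dimethyl-4-methylidene-3-(2-oxoethyl)cyclohexyl acetate | C=C1CC[C@H](OC(C)=O)C(C)(C)[C@@H]1CC=O | intermediate
13 | (1S,3R)-3-(2-hydroxyethyl)-2,2-dimethyl-4-methylidenecyclohexyl acetate | C=C1CC[C@H](OC(C)=O)C(C)(C)[C@@H]1CCO | intermediate
14 | (1S,3R)-3-(2-iodoethyl)-2,2-dimethyl-4-methylidenecyclohexyl acetate | C=C1CC[C@H](OC(C)=O)C(C)(C)[C@@H]1CCI | intermediate
15 | (2E,6E)-3,7,11-trimethyldodeca-2,6,10-trien-1-ol ((E,E)-farnesol) | CC(C)=CCC/C(C)=C/CC/C(C)=C/CO | starting material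
16 | (2E,6E)-1-bromo-3,7,11-trimethyldodeca-2,6,10-triene (farnesyl bromide) | CC(C)=CCC/C(C)=C/CC/C(C)=C/CBr | intermediate
17 | lithium (5E,9E)-6,10,14-trimethylpentadeca-5,9,13-trien-1-yn-1-ide (not isolated) | [Li]C#CCC/C=C(\C)CC/C=C(\C)CCC=C(C)C | intermediate
18 | (6E,10E)-7,11,15-trimethylhexadeca-6,10,14-trien-2-yne | CC#CCC/C=C(\C)CC/C=C(\C)CCC=C(C)C | intermediate
19 | chlorobis(cyclopentadienyl)[(2E,6E,10E)-7,11,15-trimethylhexadeca-2,6,10,14-tetraen-2-yl]zirconium (not isolated) | C/C(=C\CC/C=C(\C)CC/C=C(\C)CCC=C(C)C)[Zr](Cl)(C1C=CC=C1)C1C=CC=C1 | intermediate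
20 | (2E,6E,10E)-2-iodo-7,11,15-trimethylhexadeca-2,6,10,14-tetraene | C/C(I)=C\CC/C=C(\C)CC/C=C(\C)CCC=C(C)C | intermediate
21 | {2-[(1R,3S)-3-acetoxy-2,2-dimethyl-6-methylidenecyclohexyl]ethyl}(iodo)zinc (not isolated) | C=C1CC[C@H](OC(C)=O)C(C)(C)[C@@H]1CC[Zn]I | intermediate
22 | (1S,3R)-2,2-dimethyl-4-methylidene-3-[(3E,7E,11E)-3,8,12,16-tetramethylheptadeca-3,7,11,15-tetraen-1-yl]cyclohexyl acetate | C=C1CC[C@H](OC(C)=O)C(C)(C)[C@@H]1CC/C(C)=C/CC/C=C(\C)CC/C=C(\C)CCC=C(C)C | target

**Count and risks**

Total step count: 15. Longest linear sequence: 12 steps (steps 1–11, then step 15); the side chain takes steps 12–14.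

Steps most likely to fail:

1. Step 4. Retro-Claisen opening of the strained 1,3-dione (through the peracid adduct or adventitious nucleophiles) may outrun migration, or oxygen may enter on the C6 side. The fallback sets out from 4 and replaces the ketone mask by an epoxide. Excess mCPBA (CH2Cl2, 0 °C → rt) should epoxidise the methylene and then insert oxygen into the cyclobutanone, C6 being no longer allylic and now next to an electron-withdrawing C–O carbon, to give the spiro-epoxy lactone F1. Deoxygenation of the epoxide with WCl6/n-BuLi (THF, −78 °C → rt) comes back to the route at 7, so steps 3 and 5 fall away.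

2. Step 8. The enzyme may turn over too slowly or discriminate too little at a carbinol flanked by a quaternary carbon. The fallback sets out from 7, whose enantiomers are separated by preparative chromatography on a chiral stationary phase (amylose tris(3,5-dimethylphenylcarbamate), CO2/MeOH), taking the (1R,5S)-lactone F2. The conditions of steps 6 and 7 applied to it give the (1R,5S)-lactol F3 and then, through the (1S,3R)-hydroxy enol ether F4 (acetylated in the flask), come back to the route at 11 without any enzymatic step.

3. Step 7. The basic, slowly adding ylide may deprotonate the β,γ-unsaturated aldehyde, moving the exocyclic alkene into conjugation. The fallback sets out from 8 and uses a Peterson sequence. Me3SiCH(Li)OMe (from Me3SiCH2OMe and s-BuLi, THF, −78 °C) should add to the open aldehyde at low temperature to give the β-hydroxysilane F5. KH (THF, 0 °C → rt) then triggers syn elimination to the alkoxide of 9, which is acetylated in the flask (Ac2O) to come back to the route at 10.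

**Further compounds**

F1 | step 4 | rac-8,8-dimethylspiro[6-oxabicyclo[3.2.1]octane-2,2'-oxiran]-7-one (both epimers at the spiro carbon) | C1OC12CC[C@@H]3OC(=O)[C@H]2C3(C)C
F2 | step 8 | (1R,5S)-8,8-dimethyl-2-methylidene-6-oxabicyclo[3.2.1]octan-7-one | C=C1CC[C@@H]2OC(=O)[C@H]1C2(C)C
F3 | step 8 | (1R,5S)-8,8-dimethyl-2-methylidene-6-oxabicyclo[3.2.1]octan-7-ol (both anomers) | C=C1CC[C@@H]2OC(O)[C@H]1C2(C)C
F4 | step 8 | (1S,3R)-3-(2-methoxyethenyl)-2,2-dimethyl-4-methylidenecyclohexan-1-ol (E/Z; as potassium alkoxide, not isolated) | C=C1CC[C@H](O)C(C)(C)[C@@H]1C=COC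
F5 | step 7 | rac-cis-3-[1-hydroxy-2-methoxy-2-(trimethylsilyl)ethyl]-2,2-dimethyl-4-methylidenecyclohexan-1-ol (diastereomer mixture at the two new carbons) | C=C1CC[C@H](O)C(C)(C)[C@@H]1C(O)C(OC)[Si](C)(C)C
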